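**Retrosynthetic overview**
- The strategy rests on C10. It lies between the C1 carbonyl and the C20 CH2–O carbon, so C20–C10–C1 is a 2-formyl ketone at a lower oxidation level, and its enol oxygen on C20 can be joined to C12. Because C9, C11 and C12 of ring C carry only hydrogen in the target, they can serve as the three-carbon allyl partner.
- Disconnections: δ-lactone C7–O–C20 (closed last); C9–C10 by Claisen rearrangement of the C20 enol ether of C12; C12–O by Mitsunobu union of a ring A hydroxymethylene enone with a bicyclo[3.2.1]octene allylic alcohol.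
- Ring A comes from 4,4-dimethylcyclohexenone (asymmetric vinyl addition sets C5, ethyl formate brings C20). Rings C and D come from diethyl 4-oxocyclohexane-1,1-dicarboxylate (hydrazone alkylation sets C13; a C12–O–C17 γ-lactone tether, oxygenation of C16, then Dieckmann closure of ring D set C8 and C16).
- Ring order: rings A and C bought; γ-lactone tether; ring D; union at C12–O and then C9–C10; δ-lactone; alkene saturation and deprotection.

Key step: step 17

Remark: atoms are numbered as in the 6,7-seco-kaurane skeleton (ring A = C1–C5, C10; ring C = C8, C9, C11–C14; ring D = C8, C14, C13, C16, C15; C17 on C16; C20 on C10; C7 is the carboxyl carbon on C8). "Exo" on ring D means toward C14, "endo" toward the C9–C11–C12 bridge; the "top" face of ring C is the face on which C14 lies.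
Remark: the sense of induction of RAMP and (R)-BINAP is assigned by analogy with their standard substrates; the mirror-image reagent would be taken if a sense proved reversed.

**Route**

Step 1
Reactants: 1 4,4-dimethylcyclohex-2-en-1-one
Product: 2 4,4-dimethylcyclohexa-2,5-dien-1-one
Conditions: DDQ (1.3 equiv), dioxane, 100 °C
Reagents that add atoms: none
Why: DDQ dehydrogenation of the enone is the standard entry to 4,4-disubstituted cross-conjugated dienones, the quaternary C4 ruling out aromatisation.

Step 2
Reactants: 2 4,4-dimethylcyclohexa-2,5-dien-1-one; 3 potassium vinyltrifluoroborate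
Product: 4 (5R)-4,4-dimethyl-5-vinylcyclohex-2-en-1-one
Conditions: [Rh(cod)2]PF6 (3 mol %), (R)-BINAP (3.3 mol %), 3 (1.1 equiv), toluene/H2O (20:1), 100 °C, stopped before full conversion
Reagents that add atoms: none
Why: Rhodium/BINAP-catalysed asymmetric 1,4-addition (Hayashi–Miyaura type) of the vinyl group to one of the two homotopic enone halves of the prochiral dienone sets C5, (R)-BINAP being expected to give the (5R) product as it gives (R) adducts with cyclohex-2-enone, and the limiting boron reagent holds back a second addition.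

Step 3
Reactants: 4 (5R)-4,4-dimethyl-5-vinylcyclohex-2-en-1-one
Product: 6 (5S)-5-(hydroxymethyl)-4,4-dimethylcyclohex-2-en-1-one, via aldehyde 5 (not isolated)
Conditions: O3, CH2Cl2/MeOH (4:1), −78 °C (dye end point); Me2S; then NaBH4, −78 → −40 °C
Reagents that add atoms: ozone [O-][O+]=O
Why: Ozonolysis takes the electron-rich vinyl group in preference to the electron-poor enone alkene, and immediate low-temperature borohydride reduction converts the epimerisable aldehyde 5 into the alcohol faster than it attacks the conjugated ketone (any over-reduced allylic alcohol would be returned with MnO2), so C5 is carried through unchanged.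

Step 4
Reactants: 6 (5S)-5-(hydroxymethyl)-4,4-dimethylcyclohex-2-en-1-one
Product: 7 (5S)-5-[(tert-butyldimethylsilyloxy)methyl]-4,4-dimethylcyclohex-2-en-1-one
Conditions: TBSCl, imidazole, DMF, 0 °C → rt
Reagents that add atoms: tert-butyldimethylsilyl chloride CC(C)(C)[Si](C)(C)Cl
Why: Standard silylation of the primary alcohol, which also removes any tendency to hemiketal formation with the C1 ketone.

Step 5
Reactants: 7 (5S)-5-[(tert-butyldimethylsilyloxy)methyl]-4,4-dimethylcyclohex-2-en-1-one; 8 ethyl formate
Product: 9 (5R)-5-[(tert-butyldimethylsilyloxy)methyl]-6-(hydroxymethylene)-4,4-dimethylcyclohex-2-en-1-one (chelated enol of the 2-formyl ketone; the exocyclic carbon is C20)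
Conditions: NaH, 8 (3 equiv), EtOH (cat.), THF, 0 °C → rt; sat. aq. NH4Cl
Reagents that add atoms: none
Why: Crossed Claisen condensation (C-formylation) of the ketone enolate with ethyl formate can occur only at C10, the single enolisable α-position of the 4,4-disubstituted enone, and is driven by the stabilised enolate of the product.

Step 6
Reactants: 10 diethyl 4-oxocyclohexane-1,1-dicarboxylate; 11 (R)-1-amino-2-(methoxymethyl)pyrrolidine (RAMP)
Product: 12 RAMP hydrazone of 10
Conditions: 11 (1.1 equiv), cyclohexane, 60 °C, 4 Å molecular sieves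
Reagents that add atoms: none
Why: Condensation of the ketone with the chiral hydrazine gives the hydrazone, a single compound because the ketone is symmetrical.

Step 7
Reactants: 12 RAMP hydrazone of 10; 13 ethyl bromoacetate
Product: 14 (3R)-3-(2-ethoxy-2-oxoethyl) derivative of hydrazone 12 (C=N geometry not defined)
Conditions: LiN(iPr)2, THF, −78 → 0 °C; then 13, −100 → −78 °C
Reagents that add atoms: none
Why: Enders hydrazone alkylation, in which the lithium azaenolate chelated by the methoxymethyl arm is alkylated on one face, the (R)-auxiliary being expected by the usual model to give the (3R) centre (C13), while the quaternary geminal esters have no α-hydrogen to compete.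

Step 8
Reactants: 14 alkylated RAMP hydrazone
Product: 15 diethyl (3R)-3-(2-ethoxy-2-oxoethyl)-4-oxocyclohexane-1,1-dicarboxylate
Conditions: sat. aq. oxalic acid, Et2O, rt
Reagents that add atoms: water O
Why: Mild two-phase acid hydrolysis of the hydrazone frees the ketone without epimerising the new α-centre and returns the auxiliary.

Step 9
Reactants: 15 diethyl (3R)-3-(2-ethoxy-2-oxoethyl)-4-oxocyclohexane-1,1-dicarboxylate
Product: 16 diethyl (5R)-5-(2-ethoxy-2-oxoethyl)-4-(trimethylsilyloxy)cyclohex-3-ene-1,1-dicarboxylate
Conditions: LiN(iPr)2, TMSCl (in situ), THF, −78 °C; Et3N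
Reagents that add atoms: chlorotrimethylsilane C[Si](C)(C)Cl
Why: Kinetic deprotonation with in-situ silyl trapping takes the less substituted ketone α-CH2 (C11) in preference to the C13 methine and the less acidic ester CH2, so the silyl enol ether forms on the C11 side and C13 is not touched.

Step 10
Reactants: 16 silyl enol ether
Product: 17 diethyl (5R)-5-(2-ethoxy-2-oxoethyl)-4-oxocyclohex-2-ene-1,1-dicarboxylate
Conditions: Pd(OAc)2 (10 mol %), O2 (1 atm), DMSO, 40 °C
Reagents that add atoms: none
Why: Saegusa–Ito oxidation (palladium enolate, then β-hydride elimination) converts the silyl enol ether regiospecifically into the C9=C11 enone.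

Step 11
Reactants: 17 enone triester
Product: 19 diethyl (3aR,7aS)-2-oxo-3,3a,4,7a-tetrahydro-1-benzofuran-5,5(2H)-dicarboxylate (cis-fused γ-lactone C17(=O)–O–C12), via hydroxy triester 18 (not isolated)
Conditions: 2-methyl-CBS-oxazaborolidine (0.3 equiv, one enantiomer, that giving 18), catecholborane, toluene, −78 °C; MeOH; then CSA (5 mol %), CH2Cl2, rt
Reagents that add atoms: none
Why: Corey–Bakshi–Shibata 1,2-reduction under catalyst control (alkene flank as the larger group, the enantiomer of the catalyst being chosen to give the (S)-carbinol at C12) places the hydroxyl cis to the C13 side chain, and this cis γ-hydroxy ester closes under acid to the cis-fused γ-lactone with loss of ethanol.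

Step 12
Reactants: 19 cis-fused γ-lactone
Product: 20 3-hydroxy derivative of lactone 19 (hydroxyl on C16; C16 epimers)
Conditions: KN(SiMe3)2, THF, −78 °C, 15 min; then trans-2-(phenylsulfonyl)-3-phenyloxaziridine, −78 °C; sat. aq. NH4Cl
Reagents that add atoms: trans-2-(phenylsulfonyl)-3-phenyloxaziridine O=S(=O)(c1ccccc1)N1OC1c1ccccc1
Why: Davis hydroxylation of the lactone enolate (C16 is the only enolisable position) installs the C16 oxygen at this stage because, once ring D is closed, a planar C16 is no longer tolerated by the lactone bridge, and the configuration formed here is immaterial since the centre is re-enolised in step 14.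

Step 13
Reactants: 20 α-hydroxy lactone
Product: 21 3-(2-methoxypropan-2-yloxy) derivative of lactone 19 (mixed ketal on O16)
Conditions: 2-methoxypropene, PPTS (2 mol %), CH2Cl2, 0 °C; Et3N
Reagents that add atoms: 2-methoxypropene COC(C)=C
Why: Acid-catalysed addition of the alcohol to the enol ether (ketal formation) gives a base-stable mixed ketal that protects O16 through the enolate and hydride steps and later becomes the acetonide.

Step 14
Reactants: 21 α-alkoxy lactone
Product: 22 tricyclic β-keto lactone (bicyclo[3.2.1]oct-9(11)-ene; C7 ethyl ester on C8; C15 ketone; quaternary C16 with exo O-(2-methoxypropan-2-yl) and endo C17 lactone carbonyl bonded through oxygen to C12 on the ring C face anti to C14)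
Conditions: LiN(SiMe3)2 (1.2 equiv), THF, −78 → −20 °C; AcOH (1.2 equiv), −78 °C
Reagents that add atoms: none
Why: Dieckmann (intramolecular Claisen) condensation of the α-alkoxy lactone enolate onto the only geminal ester it can reach, the one cis to C16 across ring C, closes ring D and fixes C8, the lactone bridge holding C17 endo so that O16 ends exo at the new quaternary C16, and since the product cannot enolise the reaction is run kinetically and quenched cold to forestall retro-Claisen cleavage by ethoxide.

Step 15
Reactants: 22 tricyclic β-keto lactone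
Product: 24 bicyclic allylic alcohol (C7 ethyl ester; 12-OH on the ring C face anti to C14; endo 15-OH; 16,17-acetonide with O16 exo and C17 endo; C9=C11), via triol ketal 23 (not isolated)
Conditions: NaBH4 (excess), THF/EtOH, −40 → 20 °C; aq. NaHCO3; then PPTS (5 mol %), CH2Cl2, rt
Reagents that add atoms: none
Why: Borohydride reduction attacks the C15 ketone from the exo face (the endo face is covered by the lactone and the C9=C11 bridge) to give the endo alcohol trans to O16 and then opens the strained α-alkoxy lactone to the C17 and C12 alcohols while the neopentyl C7 ester stays, after which mild acid lets C17–OH displace methanol from the mixed ketal (transketalisation) to form the 16,17-acetonide.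

Step 16
Reactants: 24 bicyclic allylic alcohol; 9 ring A hydroxymethylene enone
Product: 25 C20 enol ether (O20 of 9 bonded to C12 on the ring C face syn to C14; remainder as in 24 and 9; enol ether geometry not fixed)
Conditions: 9 (1.5 equiv), PPh3, DIAD, toluene, 0 °C → rt
Reagents that add atoms: none
Why: Mitsunobu etherification with the acidic enol 9 as pronucleophile displaces the activated C12 oxygen with inversion, moving the ether oxygen to the top face of ring C, while the 15-OH, flanked by two quaternary carbons, is too hindered to be activated.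

Step 17
Reactants: 25 C20 enol ether
Product: 26 2-formyl enone (C9–C10 bond on the ring C face syn to C14; C11=C12; quaternary C10 with the C20 aldehyde cis to the C6 arm; remainder unchanged)
Conditions: o-xylene (0.01 M, degassed), BHT (cat.), base-washed glassware, 140 °C
Reagents that add atoms: none
Why: The allyl vinyl ether C10=C20–O–C12–C11=C9 undergoes a concerted suprafacial [3,3] sigmatropic shift in which the C9–C10 σ bond forms as the C12–O bond breaks, the alkene moves to C11=C12 and the enol ether becomes the C20 aldehyde; the closest known reaction type is the Claisen rearrangement of O-allyl enol ethers of 1,3-dicarbonyl compounds (2-allyloxymethylene ketones) to α-allyl α-formyl ketones. No ring is closed here, the six-membered array being only the chair- or boat-like transition state, and the δ-lactone is closed in step 18. C9 is controlled by the C12 ether oxygen, which is pseudoaxial on the top face of ring C, so that C10 arrives on the same face by 1,3-chirality transfer. C10 is controlled by C5, whose CH2OTBS arm lies pseudoaxial to avoid allylic strain with the exocyclic enol ether and leaves the opposite face for the incoming C9, which places C20 cis to C6. The step needs the concerted path to beat heterolysis to an allyl cation/dicarbonyl anion pair, which a non-polar acid-free medium should secure; elimination is shut off because the only β-hydrogen is at the C13 bridgehead, and the easily rotating push–pull enol ether can adopt whichever E or Z form fits both fixed faces.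

Step 18
Reactants: 26 2-formyl enone
Product: 28 protected spiro δ-lactone (lactone C7(=O)–O–C20 cis-fused to ring C; C11=C12; 16,17-acetonide; 15-OH; C6–OTBS), via hydroxy ester 27 (not isolated)
Conditions: LiAlH(OtBu)3, THF, −78 → −40 °C; aq. potassium sodium tartrate; then PPTS (10 mol %), toluene, 60 °C
Reagents that add atoms: none
Why: Chemoselective hydride reduction with the bulky aluminium reagent takes the aldehyde in the presence of the conjugated C1 ketone and the ester, and the C20 alcohol, gauche to the C7 ester across C8–C9, then lactonises under acid catalysis with loss of ethanol (base is avoided because the β-hydroxy ketone could lose formaldehyde by retro-aldol).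

Step 19
Reactants: 28 protected spiro δ-lactone
Product: 29 11,12-dihydro derivative of 28
Conditions: [Ir(cod)(PCy3)(py)]PF6 (5 mol %), H2 (1 atm), CH2Cl2, 0 °C → rt
Reagents that add atoms: none
Why: Hydroxyl-directed homogeneous hydrogenation, in which the endo 15-OH lying under C9/C11 binds iridium and delivers hydrogen to the lower face of C11=C12, an acceleration not shared by the remote, electron-poor enone alkene shielded on both faces by the C4 methyl groups; no stereocentre is formed.

Step 20
Reactants: 29 11,12-dihydro lactone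
Product: 30 CNP0546915.1
Conditions: 1 M aq. HCl, THF, 0 °C → rt
Reagents that add atoms: none
Why: Acid hydrolysis removes the silyl ether and the acetonide together, and no stereocentre carries a hydrogen α to a carbonyl group, so none can epimerise.

**Compound list**
1 | 4,4-dimethylcyclohex-2-en-1-one | CC1(C)CCC(=O)C=C1 | starting material
2 | 4,4-dimethylcyclohexa-2,5-dien-1-one | CC1(C)C=CC(=O)C=C1 | intermediate
3 | potassium vinyltrifluoroborate | [K+].C=C[B-](F)(F)F | starting material
4 | (5R)-4,4-dimethyl-5-vinylcyclohex-2-en-1-one | CC1(C)C=CC(=O)C[C@@H]1C=C | intermediate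
5 | (1S)-2,2-dimethyl-5-oxocyclohex-3-ene-1-carbaldehyde (not isolated) | CC1(C)C=CC(=O)C[C@@H]1C=O | intermediate
6 | (5S)-5-(hydroxymethyl)-4,4-dimethylcyclohex-2-en-1-one | CC1(C)C=CC(=O)C[C@@H]1CO | intermediate
7 | (5S)-5-[(tert-butyldimethylsilyloxy)methyl]-4,4-dimethylcyclohex-2-en-1-one | CC1(C)C=CC(=O)C[C@@H]1CO[Si](C)(C)C(C)(C)C | intermediate
8 | ethyl formate | CCOC=O | starting material
9 | (5R)-5-[(tert-butyldimethylsilyloxy)methyl]-6-(hydroxymethylene)-4,4-dimethylcyclohex-2-en-1-one | CC1(C)C=CC(=O)C(=CO)[C@@H]1CO[Si](C)(C)C(C)(C)C | intermediate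
10 | diethyl 4-oxocyclohexane-1,1-dicarboxylate | CCOC(=O)C1(CCC(=O)CC1)C(=O)OCC | starting material
11 | (R)-1-amino-2-(methoxymethyl)pyrrolidine (RAMP) | COC[C@H]1CCCN1N | starting material
12 | diethyl 4-{[(2R)-2-(methoxymethyl)pyrrolidin-1-yl]imino}cyclohexane-1,1-dicarboxylate | CCOC(=O)C1(C(=O)OCC)CCC(=NN2CCC[C@@H]2COC)CC1 | intermediate
13 | ethyl bromoacetate | CCOC(=O)CBr | starting material
14 | diethyl (3R)-3-(2-ethoxy-2-oxoethyl)-4-{[(2R)-2-(methoxymethyl)pyrrolidin-1-yl]imino}cyclohexane-1,1-dicarboxylate (C=N geometry not defined) | CCOC(=O)C1(C(=O)OCC)C[C@H](CC(=O)OCC)C(=NN2CCC[C@@H]2COC)CC1 | intermediate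
15 | diethyl (3R)-3-(2-ethoxy-2-oxoethyl)-4-oxocyclohexane-1,1-dicarboxylate | CCOC(=O)C1(C(=O)OCC)C[C@@H](C(=O)CC1)CC(=O)OCC | intermediate
16 | diethyl (5R)-5-(2-ethoxy-2-oxoethyl)-4-(trimethylsilyloxy)cyclohex-3-ene-1,1-dicarboxylate | CCOC(=O)C1(C(=O)OCC)C[C@H](CC(=O)OCC)C(O[Si](C)(C)C)=CC1 | intermediate
17 | diethyl (5R)-5-(2-ethoxy-2-oxoethyl)-4-oxocyclohex-2-ene-1,1-dicarboxylate | CCOC(=O)C1(C(=O)OCC)C[C@H](CC(=O)OCC)C(=O)C=C1 | intermediate
18 | diethyl (4S,5R)-5-(2-ethoxy-2-oxoethyl)-4-hydroxycyclohex-2-ene-1,1-dicarboxylate (cis; not isolated) | CCOC(=O)C1(C(=O)OCC)C[C@H](CC(=O)OCC)[C@H](O)C=C1 | intermediate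
19 | diethyl (3aR,7aS)-2-oxo-3,3a,4,7a-tetrahydro-1-benzofuran-5,5(2H)-dicarboxylate | CCOC(=O)C1(C(=O)OCC)C[C@@H]2CC(=O)O[C@@H]2C=C1 | intermediate
20 | 3-hydroxy derivative of 19 (C16–OH, C16 epimers) | CCOC(=O)C1(C(=O)OCC)C[C@@H]2C(O)C(=O)O[C@@H]2C=C1 | intermediate
21 | 3-(2-methoxypropan-2-yloxy) derivative of 19 (C16 epimers) | CCOC(=O)C1(C(=O)OCC)C[C@@H]2C(OC(C)(C)OC)C(=O)O[C@@H]2C=C1 | intermediate
22 | tricyclic β-keto lactone: C7 ethyl ester on C8, C15 ketone, C16 with exo O-(2-methoxypropan-2-yl) and endo C17(=O)–O–C12 lactone, C9=C11 | CCOC(=O)[C@@]12C[C@@H]([C@H]3C=C1)[C@@](OC(C)(C)OC)(C(=O)O3)C2=O | intermediate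
23 | triol ketal: 12-OH (face anti to C14), endo 15-OH, 17-OH, O16 as 2-methoxypropan-2-yl ether (not isolated) | CCOC(=O)[C@@]12C[C@@H]([C@H](O)C=C1)[C@@](OC(C)(C)OC)(CO)[C@H]2O | intermediate
24 | bicyclic allylic alcohol: C7 ethyl ester, 12-OH on the face anti to C14, endo 15-OH, 16,17-acetonide (O16 exo, C17 endo), C9=C11 | CCOC(=O)[C@@]12C[C@@H]([C@H](O)C=C1)[C@@]3(COC(C)(C)O3)[C@H]2O | intermediate
25 | C20 enol ether of 9 with C12 of the bicycle, oxygen on the ring C face syn to C14 (enol ether geometry not fixed) | CCOC(=O)[C@@]12C[C@@H]([C@@H](OC=C3C(=O)C=CC(C)(C)[C@H]3CO[Si](C)(C)C(C)(C)C)C=C1)[C@@]4(COC(C)(C)O4)[C@H]2O | intermediate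
26 | 2-formyl enone with C9–C10 bond (syn to C14), quaternary C10 (CHO cis to the C6 arm), C11=C12 | CCOC(=O)[C@@]12C[C@@H](C=C[C@H]1[C@]4(C=O)C(=O)C=CC(C)(C)[C@H]4CO[Si](C)(C)C(C)(C)C)[C@@]3(COC(C)(C)O3)[C@H]2O | intermediate
27 | C20 hydroxy ester from 26 (not isolated) | CCOC(=O)[C@@]12C[C@@H](C=C[C@H]1[C@]4(CO)C(=O)C=CC(C)(C)[C@H]4CO[Si](C)(C)C(C)(C)C)[C@@]3(COC(C)(C)O3)[C@H]2O | intermediate
28 | protected spiro δ-lactone with C11=C12, 16,17-acetonide, free 15-OH, C6–OTBS | CC1(C)C=CC(=O)[C@]2(COC(=O)[C@@]34C[C@@H](C=C[C@@H]23)[C@@]5(COC(C)(C)O5)[C@H]4O)[C@@H]1CO[Si](C)(C)C(C)(C)C | intermediate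
29 | 11,12-dihydro derivative of 28 | CC1(C)C=CC(=O)[C@]2(COC(=O)[C@@]34C[C@@H](CC[C@@H]23)[C@@]5(COC(C)(C)O5)[C@H]4O)[C@@H]1CO[Si](C)(C)C(C)(C)C | intermediate
30 | CNP0546915.1 (6,15,16,17-tetrahydroxy-1-oxo-6,7-seco-kaur-2-en-7,20-olide, stereoisomer as given) | CC1(C)C=CC(=O)[C@]2(COC(=O)[C@@]34C[C@@H](CC[C@@H]23)[C@@](O)(CO)[C@H]4O)[C@@H]1CO | target

**Totals**
Total step count: 20. Longest linear sequence: 15 steps (10 → 30, steps 6–20); the ring A branch (steps 1–5) joins at step 16.

**Steps most likely to fail**

Step 17 (key step). What may go wrong: heterolysis of the C12–O bond of the vinylogous formate to an allyl cation/dicarbonyl anion pair may outrun the concerted shift (recombination at C12 or at oxygen, loss of facial fidelity), or the shift may be too slow below the temperature at which 25 decomposes. Fallback, from 25 back to 28: the push–pull character is removed before the rearrangement. Luche reduction of 25 (NaBH4, CeCl3·7H2O, MeOH, −78 °C) should give the C1 allylic alcohol F1 (C1 epimers, handled base-buffered), which is silylated (Et3SiCl, imidazole, DMF) to the C1 triethylsilyl ether F2. This ordinary electron-rich allyl vinyl ether, for which ionisation is no longer favourable, should undergo an aliphatic Claisen rearrangement (toluene, 110–130 °C) to the quaternary aldehyde F3. Aldehyde reduction and acid lactonisation as in step 18 give the silylated lactone F4. Selective removal of the allylic triethylsilyl group (HF·pyridine, pyridine, THF, 0 °C) gives the allylic alcohol F5, and MnO2 (CH2Cl2) restores the C1 enone to give 28. The C1 centre created on the way is erased in the last operation.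

Step 16. What may go wrong: the oxyphosphonium ion of the concave allylic C12 alcohol may form slowly or ionise (allylic scrambling, partial retention), and the ambident enol may alkylate on carbon. Fallback, from 24 and 9 back to 25: inversion and ether formation are separated. Mitsunobu inversion of 24 with 4-nitrobenzoic acid (PPh3, DIAD, toluene), a small and strongly acidic partner suited to hindered alcohols, gives the inverted 4-nitrobenzoate F6, and methanolysis (K2CO3, MeOH) gives the C12-epimeric alcohol F7. Separately 9 is converted into its enol tosylate F8 (TsCl, Et3N, CH2Cl2, 0 °C). The sodium alkoxide of F7 (NaH, THF, 0 °C) then adds to F8 and expels tosylate (addition–elimination at the vinylic carbon, retention at C12), giving 25.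

Step 14. What may go wrong: closure to the strained cage may stall, or, because the product cannot be drained as an enolate, ethoxide may reverse the condensation (retro-Claisen) or open the lactone. Fallback, from 18 back to 24: the lactone tether is given up so that ring D closes to an enolisable β-keto ester. Compound 18 is intercepted before lactonisation as its silyl ether F9 (TBSOTf, 2,6-lutidine, CH2Cl2, −78 °C). A classical Dieckmann condensation (KOtBu, THF, 0 °C) of the side-chain ester enolate onto the geminal ester cis to it, driven by the product enolate, gives the bicyclic β-keto ester F10. Hydroxylation of its potassium enolate with the same oxaziridine from the open exo face gives the 16-hydroxy keto ester F11. NaBH4 (EtOH, 0 °C → rt) reduces the C15 ketone from the exo face and the α-hydroxy ester to the C17 carbinol, giving the triol F12. 2,2-Dimethoxypropane with PPTS gives the 16,17-acetonide F13 (the 1,2-diol forms the dioxolane), and Bu4NF (THF) frees the C12 alcohol to give 24.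

**Further compounds**
F1 | step 17 | C1 allylic alcohol from 25 (C1 epimers) | CCOC(=O)[C@@]12C[C@@H]([C@@H](OC=C3C(O)C=CC(C)(C)[C@H]3CO[Si](C)(C)C(C)(C)C)C=C1)[C@@]4(COC(C)(C)O4)[C@H]2O
F2 | step 17 | C1 triethylsilyl ether of F1 | CCOC(=O)[C@@]12C[C@@H]([C@@H](OC=C3C(O[Si](CC)(CC)CC)C=CC(C)(C)[C@H]3CO[Si](C)(C)C(C)(C)C)C=C1)[C@@]4(COC(C)(C)O4)[C@H]2O
F3 | step 17 | rearranged quaternary aldehyde with C1–OSiEt3 | CCOC(=O)[C@@]12C[C@@H](C=C[C@H]1[C@]4(C=O)C(O[Si](CC)(CC)CC)C=CC(C)(C)[C@H]4CO[Si](C)(C)C(C)(C)C)[C@@]3(COC(C)(C)O3)[C@H]2O
F4 | step 17 | δ-lactone with C1–OSiEt3 | CC1(C)C=CC(O[Si](CC)(CC)CC)[C@]2(COC(=O)[C@@]34C[C@@H](C=C[C@@H]23)[C@@]5(COC(C)(C)O5)[C@H]4O)[C@@H]1CO[Si](C)(C)C(C)(C)C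
F5 | step 17 | δ-lactone with free C1 allylic alcohol | CC1(C)C=CC(O)[C@]2(COC(=O)[C@@]34C[C@@H](C=C[C@@H]23)[C@@]5(COC(C)(C)O5)[C@H]4O)[C@@H]1CO[Si](C)(C)C(C)(C)C
F6 | step 16 | C12-inverted 4-nitrobenzoate of 24 | CCOC(=O)[C@@]12C[C@@H]([C@@H](OC(=O)c3ccc(cc3)[N+](=O)[O-])C=C1)[C@@]4(COC(C)(C)O4)[C@H]2O
F7 | step 16 | C12-epimer of 24 (12-OH syn to C14) | CCOC(=O)[C@@]12C[C@@H]([C@@H](O)C=C1)[C@@]3(COC(C)(C)O3)[C@H]2O
F8 | step 16 | enol tosylate of 9 | CC1(C)C=CC(=O)C(=COS(=O)(=O)c2ccc(C)cc2)[C@@H]1CO[Si](C)(C)C(C)(C)C
F9 | step 14 | tert-butyldimethylsilyl ether of 18 | CCOC(=O)C1(C(=O)OCC)C[C@H](CC(=O)OCC)[C@H](O[Si](C)(C)C(C)(C)C)C=C1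
F10 | step 14 | bicyclic β-keto ester (C15 ketone, C17 ethyl ester on C16, C12–OTBS) | CCOC(=O)[C@@]12C[C@@H]([C@H](O[Si](C)(C)C(C)(C)C)C=C1)C(C(=O)OCC)C2=O
F11 | step 14 | 16-hydroxy β-keto ester (OH exo) | CCOC(=O)[C@@]12C[C@@H]([C@H](O[Si](C)(C)C(C)(C)C)C=C1)[C@@](O)(C(=O)OCC)C2=O
F12 | step 14 | 15,16,17-triol with C12–OTBS | CCOC(=O)[C@@]12C[C@@H]([C@H](O[Si](C)(C)C(C)(C)C)C=C1)[C@@](O)(CO)[C@H]2O
F13 | step 14 | 16,17-acetonide with C12–OTBS | CCOC(=O)[C@@]12C[C@@H]([C@H](O[Si](C)(C)C(C)(C)C)C=C1)[C@@]3(COC(C)(C)O3)[C@H]2O
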